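The data were computed with made-up constants; noise was put on by code.

In this flask, target and isomer of the product together cannot pass 80.0 % of the starting material charged, because on the list of suspects each target costs one partner, the isomer comes from target, and the partner, the limiting reagent, is charged short.

| flask | starting material | partner | free catalyst | remark | time |
|---|---|---|---|---|---|
| larch | 2 mM | 0.80 equiv | 22 mol% | run made earlier |  |
| flask | 2.0 mM | 0.800 equiv | 11 mol% |  | 5.0 min |

larch run (percent of the starting material charged)

| time / s | target / % | isomer of the product / % |
|---|---|---|
| 10.0 | 61.8 | 9.7 |
| 12.0 | 62.6 | 12.8 |
| 15.0 | 60.8 | 18.4 |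
| 25.0 | 55.7 | 23.2 |
| 40.0 | 54.3 | 25.1 |
| 60.0 | 54.6 | 24.8 |
| 90.0 | 55.1 | 24.8 |

(readings scatter by 0.5 percentage points)

- on the list of suspects stand: starting material + free catalyst <-> catalyst intermediate A; partner + catalyst intermediate A -> catalyst intermediate B; catalyst intermediate B <-> released group + catalyst intermediate C; catalyst intermediate C -> free catalyst + target; target + free catalyst <-> isomer of the product + free catalyst
- no earlier run changes the charge of free catalyst; that part of a forecast is a guess

* the target standing at 5.0 min, as a percentage of the starting material charged
* the isomer of the product standing at 5.0 min, as a percentage of the starting material charged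

Does the larch run reach that ceiling? Its last reading adds up to 79.9 %, so yes, within the scatter.

How is the pool divided? Take the symmetric case as zero: equal shares give 40.0 % each. The larch run stands off that. Its readings are flat from 40.0 s on, and over those last readings the isomer divided by the target, the split 0.455, reads below one.

Does less catalyst move the split? Free catalyst stands on both sides of the step from target to isomer, so I keep the split. My reckoning is therefore target 55.0 % and isomer 25.0 %.

Is there time? Between 10.0 s and 25.0 s the larch isomer closes on its last value at 0.150 /s. Scaled to this catalyst charge that is 0.0748 /s, one relaxation time of 13.4 s, and the flask gets 22.4 of them.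

The weak spot? That scaling is a guess, since no earlier run changes the catalyst. Also, about 20.0 % of the starting material should stay unconverted in this flask, more than the 11 mol% of catalyst, and it can hold catalyst as catalyst intermediate A. The allowance of 22.4 is my answer, so I keep my numbers.

The forecast, close to mine but not identical, says 55.2 % of target and 24.7 % of isomer: “Equilibrium is probably still reached”.

The flask gives 55.2 % of target and 24.8 % of isomer of the product.

    starting material + free catalyst ⇌ catalyst intermediate A (K = 150 /M, k = 9300 /M/s)
    partner + catalyst intermediate A → catalyst intermediate B (k = 20000 /M/s)
    catalyst intermediate B ⇌ released group + catalyst intermediate C (K = 0.00160 M, k = 1.10 /s)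
    catalyst intermediate C → free catalyst + target (k = 1.70 /s)
    target + free catalyst ⇌ isomer of the product + free catalyst, rate k5*[free catalyst]*[target] forward; the back reaction follows from the equilibrium constant (K = 0.450, k = 150 /M/s)

In this flask at 5.00 min, free catalyst stands at 94.5 % of the catalyst charged, with 5.50 % as catalyst intermediate A. For a second flask, like this one but charged with 0.480 equiv of partner, the same split on that smaller pool gives target 33.0 % and isomer 15.0 %. That flask holds 33.1 % of target and 14.9 % of isomer.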